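**Strategy.** The route rests on disconnecting the C2=C3 double bond of pyranone ring C, the vinylogous-ester alkene that links C3 (alpha to the C4 ketone) to C2 (bearing ring B and O1). A thermal intramolecular Wittig reaction of a keto-stabilised ylide at C3 with an aryl benzoate carbonyl at C2 closes ring C and installs the flavone oxidation level in one neutral operation, so the acid-labile, electron-rich benzylic C2'–N centre at C8 is not disturbed. The precursor is a pentasubstituted ring A arene carrying the N-Boc (R)-piperidine at C8, the benzoate on the C8a oxygen, the phosphoranylidene-acetyl group at C4a and methyl ethers at O5 and O7.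

Key step: step 11

Remark: flavone numbering with primed piperidine locants is used; C2' is (R) in the target (CIP order N > C8 > C3' > H) and keeps this descriptor in every intermediate from compound 10 onward.

Step 1
Reactants: 1 2-hydroxy-4,6-dimethoxybenzaldehyde; 2 N-bromosuccinimide
Product: 3 3-bromo-2-hydroxy-4,6-dimethoxybenzaldehyde
Conditions: NBS, i-Pr2NH (cat.), CH2Cl2, 0 °C
Reagents that add atoms: N-bromosuccinimide, O=C1CCC(=O)N1Br
Why: Electrophilic aromatic bromination in which the amine-bound bromine is delivered through hydrogen bonding to the chelated 2-hydroxyl, so substitution should occur at C3, the only free ortho position, and it is done before any stereocentre exists.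

Step 2
Reactants: 3 3-bromo-2-hydroxy-4,6-dimethoxybenzaldehyde; 4 benzyl bromide
Product: 5 2-(benzyloxy)-3-bromo-4,6-dimethoxybenzaldehyde
Conditions: BnBr, K2CO3, DMF, 50 °C
Reagents that add atoms: benzyl bromide, BrCc1ccccc1
Why: Williamson ether synthesis on the phenoxide gives a benzyl ether that should withstand organomagnesium and organolithium reagents and can later be removed by neutral hydrogenolysis.

Step 3
Reactants: 5 2-(benzyloxy)-3-bromo-4,6-dimethoxybenzaldehyde; 6 (S)-2-methylpropane-2-sulfinamide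
Product: 7 (S)-N-{(E)-[2-(benzyloxy)-3-bromo-4,6-dimethoxyphenyl]methylidene}-2-methylpropane-2-sulfinamide
Conditions: Ti(OEt)4, THF, 65 °C
Reagents that add atoms: (S)-2-methylpropane-2-sulfinamide, CC(C)(C)[S@](=O)N
Why: Ti(OEt)4-mediated dehydrative condensation of an aldehyde with tert-butanesulfinamide should give the E-sulfinyl imine without loss of configuration at sulfur.

Step 4
Reactants: 7 (S)-N-{(E)-[2-(benzyloxy)-3-bromo-4,6-dimethoxyphenyl]methylidene}-2-methylpropane-2-sulfinamide; 8 1-bromo-4-chlorobutane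
Product: 10 (S)-N-{(1R)-1-[2-(benzyloxy)-3-bromo-4,6-dimethoxyphenyl]-5-chloropentyl}-2-methylpropane-2-sulfinamide, via 4-chlorobutylmagnesium bromide 9 (not isolated)
Conditions: 8, Mg, THF, 25 °C; then 7, CH2Cl2, −48 °C; aq. NH4Cl
Reagents that add atoms: 1-bromo-4-chlorobutane, ClCCCCBr, delivered as its Grignard reagent 9, ClCCCC[Mg]Br
Why: Grignard 1,2-addition to an N-tert-butanesulfinyl aldimine through a six-membered chair transition state with magnesium on the sulfinyl oxygen, so that (S)-sulfur should direct the alkyl group to the Re face of C=N and set C2' as (R), the minor diastereomer being separable at this stage.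

Step 5
Reactants: 10 (S)-N-{(1R)-1-[2-(benzyloxy)-3-bromo-4,6-dimethoxyphenyl]-5-chloropentyl}-2-methylpropane-2-sulfinamide
Product: 11 (2R)-2-[2-(benzyloxy)-3-bromo-4,6-dimethoxyphenyl]-1-[(S)-2-methylpropane-2-sulfinyl]piperidine
Conditions: KN(SiMe3)2, THF, 0 → 20 °C
Reagents that add atoms: none
Why: Intramolecular N-alkylation (6-exo-tet SN2) of the sulfinamide anion on the primary chloride should close the piperidine without touching C2'.

Step 6
Reactants: 11 (2R)-2-[2-(benzyloxy)-3-bromo-4,6-dimethoxyphenyl]-1-[(S)-2-methylpropane-2-sulfinyl]piperidine; 12 di-tert-butyl dicarbonate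
Product: 14 tert-butyl (2R)-2-[2-(benzyloxy)-3-bromo-4,6-dimethoxyphenyl]piperidine-1-carboxylate, via piperidinium chloride 13 (not isolated)
Conditions: HCl (4 M in dioxane), MeOH, 0 °C; then Et3N, Boc2O, CH2Cl2, 20 °C
Reagents that add atoms: di-tert-butyl dicarbonate, CC(C)(C)OC(=O)OC(=O)OC(C)(C)C
Why: Brief, cold acidolysis of the S–N bond followed by carbamate formation exchanges the auxiliary for a Boc group that should tolerate the organolithium, phosphine and thermal steps, the protonated amine being a poor leaving group so that C2' stays intact.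

Step 7
Reactants: 14 tert-butyl (2R)-2-[2-(benzyloxy)-3-bromo-4,6-dimethoxyphenyl]piperidine-1-carboxylate; 15 2-chloro-N-methoxy-N-methylacetamide
Product: 17 tert-butyl (2R)-2-[2-(benzyloxy)-3-(chloroacetyl)-4,6-dimethoxyphenyl]piperidine-1-carboxylate, via aryllithium 16 (not isolated)
Conditions: n-BuLi, THF, −78 °C; then 15, −78 → −40 °C; aq. NH4Cl
Reagents that add atoms: 2-chloro-N-methoxy-N-methylacetamide, CON(C)C(=O)CCl
Why: Bromine–lithium exchange followed by Weinreb ketone synthesis, in which the aryllithium adds once to give a stable chelate that releases the α-chloro ketone only on quench, should place the C4–C3 unit at C4a regiospecifically and without any Lewis acid.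

Step 8
Reactants: 17 tert-butyl (2R)-2-[2-(benzyloxy)-3-(chloroacetyl)-4,6-dimethoxyphenyl]piperidine-1-carboxylate; 18 triphenylphosphine
Product: 19 {2-[2-(benzyloxy)-3-[(2R)-1-(tert-butoxycarbonyl)piperidin-2-yl]-4,6-dimethoxyphenyl]-2-oxoethyl}triphenylphosphonium chloride
Conditions: PPh3, toluene, 70 °C
Reagents that add atoms: triphenylphosphine, c1ccc(P(c2ccccc2)c2ccccc2)cc1
Why: SN2 quaternisation of the phosphine by the α-chloro ketone is carried out while the C8a oxygen is still benzylated, so that an ortho-hydroxy chloro ketone prone to benzofuranone closure never exists.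

Step 9
Reactants: 19 {2-[2-(benzyloxy)-3-[(2R)-1-(tert-butoxycarbonyl)piperidin-2-yl]-4,6-dimethoxyphenyl]-2-oxoethyl}triphenylphosphonium chloride
Product: 20 {2-[3-[(2R)-1-(tert-butoxycarbonyl)piperidin-2-yl]-2-hydroxy-4,6-dimethoxyphenyl]-2-oxoethyl}triphenylphosphonium chloride
Conditions: H2 (1 atm), 10% Pd/C, MeOH, 20 °C
Reagents that add atoms: none
Why: Heterogeneous catalytic hydrogenolysis of the aryl benzyl ether under neutral conditions should free the C8a phenol while the phosphonium group, the aryl ketone and the carbamate stay intact.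

Step 10
Reactants: 20 {2-[3-[(2R)-1-(tert-butoxycarbonyl)piperidin-2-yl]-2-hydroxy-4,6-dimethoxyphenyl]-2-oxoethyl}triphenylphosphonium chloride; 21 benzoyl chloride
Product: 23 tert-butyl (2R)-2-{2-(benzoyloxy)-4,6-dimethoxy-3-[(triphenyl-λ5-phosphanylidene)acetyl]phenyl}piperidine-1-carboxylate, via hydroxy ylide 22 (not isolated)
Conditions: aq. Na2CO3, CH2Cl2, 20 °C; then BzCl, pyridine, CH2Cl2, 0 °C
Reagents that add atoms: benzoyl chloride, O=C(Cl)c1ccccc1
Why: Deprotonation of the acidic phosphonium methylene gives the keto-stabilised ylide, and Schotten–Baumann-type acylation in pyridine should then occur at the phenolic oxygen, as is known for (2-hydroxyphenacylidene)triphenylphosphoranes.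

Step 11
Reactants: 23 tert-butyl (2R)-2-{2-(benzoyloxy)-4,6-dimethoxy-3-[(triphenyl-λ5-phosphanylidene)acetyl]phenyl}piperidine-1-carboxylate
Product: 24 tert-butyl (2R)-2-(5,7-dimethoxy-4-oxo-2-phenyl-4H-chromen-8-yl)piperidine-1-carboxylate
Conditions: toluene, 110 °C, argon
Reagents that add atoms: none
Why: The nucleophilic ylide carbon C3 adds to the carbonyl carbon of the C8a benzoate (the future C2) to give a betaine that closes to a 1,2-oxaphosphetane, and cycloreversion expels Ph3P=O to leave the C2=C3 enol-ether double bond at the flavone oxidation level. The closest known reaction type is the thermal intramolecular ester Wittig cyclisation of (2-acyloxyphenacylidene)triphenylphosphoranes to chromones and flavones. Ring C is closed in a 6-exo-trig mode, the attacked C=O being exocyclic to the forming O1–C2–C3–C4–C4a–C8a ring. No stereocentre is created, and C2' should be untouched because the medium is neutral and aprotic and the C8a oxygen stays acylated until it becomes O1, so no ortho-quinone methide can form. The selectivity needed is olefination over transfer of the benzoyl group from oxygen to the ylide carbon; it is secured by the rigid ortho placement of ylide and ester on ring A and by the apolar solvent, which disfavours phenoxide expulsion, while the regiochemistry of closure is fixed because only the C8a oxygen is acylated and O5 is a methyl ether.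

Step 12
Reactants: 24 tert-butyl (2R)-2-(5,7-dimethoxy-4-oxo-2-phenyl-4H-chromen-8-yl)piperidine-1-carboxylate
Product: 25 5,7-dimethoxy-2-phenyl-8-[(2R)-piperidin-2-yl]-4H-chromen-4-one
Conditions: CF3CO2H, CH2Cl2, 0 °C; aq. NaHCO3 work-up
Reagents that add atoms: none
Why: Acid-mediated carbamate cleavage (loss of the tert-butyl cation, then decarboxylation) should be safe here because all three ring A oxygens are now conjugated to the C4 carbonyl, which disfavours ionisation of the C2'–N bond.

Step 13
Reactants: 25 5,7-dimethoxy-2-phenyl-8-[(2R)-piperidin-2-yl]-4H-chromen-4-one; 26 formaldehyde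
Product: 27 5,7-dimethoxy-8-[(2R)-1-methylpiperidin-2-yl]-2-phenyl-4H-chromen-4-one
Conditions: 37% aq. HCHO, NaBH(OAc)3, ClCH2CH2Cl, 20 °C
Reagents that add atoms: formaldehyde, C=O
Why: Reductive amination (iminium formation, then hydride transfer) should methylate nitrogen while the methyl ethers still block Mannich reactivity of ring A, the pyranone being inert to this mild hydride.

Step 14
Reactants: 27 5,7-dimethoxy-8-[(2R)-1-methylpiperidin-2-yl]-2-phenyl-4H-chromen-4-one
Product: 28 5,7-dihydroxy-8-[(2R)-1-methylpiperidin-2-yl]-2-phenyl-4H-chromen-4-one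
Conditions: BBr3, CH2Cl2, −78 → 20 °C; MeOH, 0 °C; aq. NaHCO3
Reagents that add atoms: none
Why: Lewis acid-mediated aryl methyl ether cleavage, in which BBr3 coordinates the ether oxygens (O5 assisted by chelation to the C4 carbonyl) and bromide removes the methyl groups, should give the target if the mixture is kept at or below 20 °C and neutralised cold to avoid reversible opening at C2'.

**Compound list**

1 | 2-hydroxy-4,6-dimethoxybenzaldehyde | COc1cc(O)c(C=O)c(OC)c1 | starting material
2 | N-bromosuccinimide | O=C1CCC(=O)N1Br | starting material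
3 | 3-bromo-2-hydroxy-4,6-dimethoxybenzaldehyde | O=Cc1c(O)c(Br)c(OC)cc1OC | intermediate
4 | benzyl bromide | BrCc1ccccc1 | starting material
5 | 2-(benzyloxy)-3-bromo-4,6-dimethoxybenzaldehyde | O=Cc1c(OCc2ccccc2)c(Br)c(OC)cc1OC | intermediate
6 | (S)-2-methylpropane-2-sulfinamide | CC(C)(C)[S@](=O)N | starting material
7 | (S)-N-{(E)-[2-(benzyloxy)-3-bromo-4,6-dimethoxyphenyl]methylidene}-2-methylpropane-2-sulfinamide | CC(C)(C)[S@](=O)/N=C/c1c(OCc2ccccc2)c(Br)c(OC)cc1OC | intermediate
8 | 1-bromo-4-chlorobutane | ClCCCCBr | starting material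
9 | 4-chlorobutylmagnesium bromide (not isolated) | ClCCCC[Mg]Br | intermediate
10 | (S)-N-{(1R)-1-[2-(benzyloxy)-3-bromo-4,6-dimethoxyphenyl]-5-chloropentyl}-2-methylpropane-2-sulfinamide | CC(C)(C)[S@](=O)N[C@H](CCCCCl)c1c(OCc2ccccc2)c(Br)c(OC)cc1OC | intermediate
11 | (2R)-2-[2-(benzyloxy)-3-bromo-4,6-dimethoxyphenyl]-1-[(S)-2-methylpropane-2-sulfinyl]piperidine | CC(C)(C)[S@](=O)N1CCCC[C@@H]1c1c(OCc2ccccc2)c(Br)c(OC)cc1OC | intermediate
12 | di-tert-butyl dicarbonate | CC(C)(C)OC(=O)OC(=O)OC(C)(C)C | starting material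
13 | (2R)-2-[2-(benzyloxy)-3-bromo-4,6-dimethoxyphenyl]piperidinium chloride (not isolated) | [Cl-].[NH2+]1CCCC[C@@H]1c1c(OCc2ccccc2)c(Br)c(OC)cc1OC | intermediate
14 | tert-butyl (2R)-2-[2-(benzyloxy)-3-bromo-4,6-dimethoxyphenyl]piperidine-1-carboxylate | CC(C)(C)OC(=O)N1CCCC[C@@H]1c1c(OCc2ccccc2)c(Br)c(OC)cc1OC | intermediate
15 | 2-chloro-N-methoxy-N-methylacetamide | CON(C)C(=O)CCl | starting material
16 | tert-butyl (2R)-2-[2-(benzyloxy)-3-lithio-4,6-dimethoxyphenyl]piperidine-1-carboxylate (not isolated) | CC(C)(C)OC(=O)N1CCCC[C@@H]1c1c(OCc2ccccc2)c([Li])c(OC)cc1OC | intermediate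
17 | tert-butyl (2R)-2-[2-(benzyloxy)-3-(chloroacetyl)-4,6-dimethoxyphenyl]piperidine-1-carboxylate | CC(C)(C)OC(=O)N1CCCC[C@@H]1c1c(OCc2ccccc2)c(C(=O)CCl)c(OC)cc1OC | intermediate
18 | triphenylphosphine | c1ccc(P(c2ccccc2)c2ccccc2)cc1 | starting material
19 | {2-[2-(benzyloxy)-3-[(2R)-1-(tert-butoxycarbonyl)piperidin-2-yl]-4,6-dimethoxyphenyl]-2-oxoethyl}triphenylphosphonium chloride | CC(C)(C)OC(=O)N1CCCC[C@@H]1c1c(OCc2ccccc2)c(C(=O)C[P+](c2ccccc2)(c2ccccc2)c2ccccc2)c(OC)cc1OC.[Cl-] | intermediate
20 | {2-[3-[(2R)-1-(tert-butoxycarbonyl)piperidin-2-yl]-2-hydroxy-4,6-dimethoxyphenyl]-2-oxoethyl}triphenylphosphonium chloride | CC(C)(C)OC(=O)N1CCCC[C@@H]1c1c(O)c(C(=O)C[P+](c2ccccc2)(c2ccccc2)c2ccccc2)c(OC)cc1OC.[Cl-] | intermediate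
21 | benzoyl chloride | O=C(Cl)c1ccccc1 | starting material
22 | tert-butyl (2R)-2-{2-hydroxy-4,6-dimethoxy-3-[(triphenyl-λ5-phosphanylidene)acetyl]phenyl}piperidine-1-carboxylate (not isolated) | CC(C)(C)OC(=O)N1CCCC[C@@H]1c1c(O)c(C(=O)C=P(c2ccccc2)(c2ccccc2)c2ccccc2)c(OC)cc1OC | intermediate
23 | tert-butyl (2R)-2-{2-(benzoyloxy)-4,6-dimethoxy-3-[(triphenyl-λ5-phosphanylidene)acetyl]phenyl}piperidine-1-carboxylate | CC(C)(C)OC(=O)N1CCCC[C@@H]1c1c(OC(=O)c2ccccc2)c(C(=O)C=P(c2ccccc2)(c2ccccc2)c2ccccc2)c(OC)cc1OC | intermediate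
24 | tert-butyl (2R)-2-(5,7-dimethoxy-4-oxo-2-phenyl-4H-chromen-8-yl)piperidine-1-carboxylate | CC(C)(C)OC(=O)N1CCCC[C@@H]1c1c(OC)cc(OC)c2c(=O)cc(-c3ccccc3)oc12 | intermediate
25 | 5,7-dimethoxy-2-phenyl-8-[(2R)-piperidin-2-yl]-4H-chromen-4-one | N1CCCC[C@@H]1c1c(OC)cc(OC)c2c(=O)cc(-c3ccccc3)oc12 | intermediate
26 | formaldehyde | C=O | starting material
27 | 5,7-dimethoxy-8-[(2R)-1-methylpiperidin-2-yl]-2-phenyl-4H-chromen-4-one | CN1CCCC[C@@H]1c1c(OC)cc(OC)c2c(=O)cc(-c3ccccc3)oc12 | intermediate
28 | 5,7-dihydroxy-8-[(2R)-1-methylpiperidin-2-yl]-2-phenyl-4H-chromen-4-one | CN1CCCC[C@@H]1c1c(O)cc(O)c2c(=O)cc(-c3ccccc3)oc12 | target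

Total step count: 14. Longest linear sequence: 14 steps (1 to 28).

**Steps most likely to fail**

Step 11. The tetrahedral adduct of the ylide carbon and the benzoate may collapse with loss of phenoxide (benzoyl migration to C3) faster than it closes to the oxaphosphetane, or the crowded ester may react so slowly that the carbamate degrades on long heating. The fallback builds ring C by a Baker–Venkataraman sequence and sets out from bromide 14. Lithiation as in step 7 and acylation with N-methoxy-N-methylacetamide should give tert-butyl (2R)-2-[3-acetyl-2-(benzyloxy)-4,6-dimethoxyphenyl]piperidine-1-carboxylate F1. Hydrogenolysis (H2, Pd/C) should give tert-butyl (2R)-2-(3-acetyl-2-hydroxy-4,6-dimethoxyphenyl)piperidine-1-carboxylate F2, and benzoylation (BzCl, pyridine) the ester tert-butyl (2R)-2-[3-acetyl-2-(benzoyloxy)-4,6-dimethoxyphenyl]piperidine-1-carboxylate F3. LiN(SiMe3)2 in THF should then induce the O-to-C benzoyl shift to the diketone tert-butyl (2R)-2-[2-hydroxy-4,6-dimethoxy-3-(3-oxo-3-phenylpropanoyl)phenyl]piperidine-1-carboxylate F4. HCl in acetic acid should effect cyclodehydration with loss of the Boc group, and neutralisation brings the material back to the route at amine 25.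

Step 10. Acylation may take place at the ylide carbon (or at its enolate-type oxygen) in place of the crowded, hydrogen-bonded phenol oxygen, which would consume the ylide in an unreactive diacyl form. The fallback assembles the same ylide from the carboxylic acid side and also sets out from bromide 14. Lithiation as in step 7 and quenching with CO2 should give 2-(benzyloxy)-3-[(2R)-1-(tert-butoxycarbonyl)piperidin-2-yl]-4,6-dimethoxybenzoic acid F5. Hydrogenolysis should give 3-[(2R)-1-(tert-butoxycarbonyl)piperidin-2-yl]-2-hydroxy-4,6-dimethoxybenzoic acid F6, and benzoylation of the phenol (BzCl, pyridine, aqueous work-up) 2-(benzoyloxy)-3-[(2R)-1-(tert-butoxycarbonyl)piperidin-2-yl]-4,6-dimethoxybenzoic acid F7. Silylation (t-BuMe2SiCl, imidazole) should give tert-butyldimethylsilyl 2-(benzoyloxy)-3-[(2R)-1-(tert-butoxycarbonyl)piperidin-2-yl]-4,6-dimethoxybenzoate F8. C-Acylation of Ph3P=CHSiMe3 by this silyl ester in THF, with loss of the silyl groups as a disiloxane, should deliver ylide 23, where the route is rejoined before step 11.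

Step 14. Once O7 is unmasked beside the Lewis acid-complexed amine, reversible heterolysis of the C2'–N bond may erode configurational purity, or cleavage at O7 may stay incomplete. The fallback is a two-stage dealkylation by different mechanisms and sets out from 27. BCl3 in CH2Cl2 at −78 to 0 °C should cleave only the chelated O5 methyl ether to give 5-hydroxy-7-methoxy-8-[(2R)-1-methylpiperidin-2-yl]-2-phenyl-4H-chromen-4-one F9. SN2 demethylation at O7 with NaSEt in DMF at 110 °C, under basic conditions in which nitrogen is unprotonated and a poor leaving group, should then give the target 28.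

**Further compounds**

F1 | step 11 | tert-butyl (2R)-2-[3-acetyl-2-(benzyloxy)-4,6-dimethoxyphenyl]piperidine-1-carboxylate | CC(C)(C)OC(=O)N1CCCC[C@@H]1c1c(OCc2ccccc2)c(C(C)=O)c(OC)cc1OC
F2 | step 11 | tert-butyl (2R)-2-(3-acetyl-2-hydroxy-4,6-dimethoxyphenyl)piperidine-1-carboxylate | CC(C)(C)OC(=O)N1CCCC[C@@H]1c1c(O)c(C(C)=O)c(OC)cc1OC
F3 | step 11 | tert-butyl (2R)-2-[3-acetyl-2-(benzoyloxy)-4,6-dimethoxyphenyl]piperidine-1-carboxylate | CC(C)(C)OC(=O)N1CCCC[C@@H]1c1c(OC(=O)c2ccccc2)c(C(C)=O)c(OC)cc1OC
F4 | step 11 | tert-butyl (2R)-2-[2-hydroxy-4,6-dimethoxy-3-(3-oxo-3-phenylpropanoyl)phenyl]piperidine-1-carboxylate | CC(C)(C)OC(=O)N1CCCC[C@@H]1c1c(O)c(C(=O)CC(=O)c2ccccc2)c(OC)cc1OC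
F5 | step 10 | 2-(benzyloxy)-3-[(2R)-1-(tert-butoxycarbonyl)piperidin-2-yl]-4,6-dimethoxybenzoic acid | CC(C)(C)OC(=O)N1CCCC[C@@H]1c1c(OCc2ccccc2)c(C(=O)O)c(OC)cc1OC
F6 | step 10 | 3-[(2R)-1-(tert-butoxycarbonyl)piperidin-2-yl]-2-hydroxy-4,6-dimethoxybenzoic acid | CC(C)(C)OC(=O)N1CCCC[C@@H]1c1c(O)c(C(=O)O)c(OC)cc1OC
F7 | step 10 | 2-(benzoyloxy)-3-[(2R)-1-(tert-butoxycarbonyl)piperidin-2-yl]-4,6-dimethoxybenzoic acid | CC(C)(C)OC(=O)N1CCCC[C@@H]1c1c(OC(=O)c2ccccc2)c(C(=O)O)c(OC)cc1OC
F8 | step 10 | tert-butyldimethylsilyl 2-(benzoyloxy)-3-[(2R)-1-(tert-butoxycarbonyl)piperidin-2-yl]-4,6-dimethoxybenzoate | CC(C)(C)OC(=O)N1CCCC[C@@H]1c1c(OC(=O)c2ccccc2)c(C(=O)O[Si](C)(C)C(C)(C)C)c(OC)cc1OC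
F9 | step 14 | 5-hydroxy-7-methoxy-8-[(2R)-1-methylpiperidin-2-yl]-2-phenyl-4H-chromen-4-one | CN1CCCC[C@@H]1c1c(OC)cc(O)c2c(=O)cc(-c3ccccc3)oc12
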